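The furan ring is made by an acylation-triggered [3,3]-sigmatropic rearrangement (oxa-Fischer benzofuran synthesis) of an O-aryl ketoxime ether, not by alkyne or Wittig annulation. The plan exploits the fact that O1 is flanked by C7, which bears the 1,1-dimethylallyl group, and by C3a: one phenol oxygen first relays a prenyl group to C7 (aromatic Claisen) and then, as an N–O tether, delivers the acetophenone methyl carbon to C3a, the only free ortho carbon. The key step forms C3–C3a and O1–C2 in one operation with fixed regiochemistry. Its precursor is the oxime ether of a hindered O-arylhydroxylamine and a 2-prenylated acetophenone.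

Key step: step 9

Remark: the target has no stereocentre and no stereogenic double bond, so it is achiral and needs no enantiocontrol.
Remark: MSH (O-mesitylsulfonylhydroxylamine) is treated as a reagent, freshly prepared from commercial ethyl O-(mesitylsulfonyl)acetohydroxamate (HClO4, dioxane, 0 °C) and used as a CH2Cl2 solution.

Step 1
Reactants: 1 3-hydroxy-5-methoxybenzaldehyde
Product: 2 3-methoxy-5-(triisopropylsilyloxy)benzaldehyde
Conditions: TIPSCl (1.1 equiv), imidazole (2 equiv), DMF, 0 °C → rt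
Reagents that add atoms: triisopropylsilyl chloride, CC(C)[Si](Cl)(C(C)C)C(C)C
Why: Imidazole-mediated silylation of the only hydroxyl group; the bulky TIPS ether tolerates organolithium reagents and later shields both flanking ring carbons from lithiation.

Step 2
Reactants: 2 3-methoxy-5-(triisopropylsilyloxy)benzaldehyde
Product: 5 1-[3-methoxy-2-(3-methylbut-2-en-1-yl)-5-(triisopropylsilyloxy)phenyl]ethan-1-ol (racemic), via lithium alkoxide 3 (not isolated), via ortho-lithiated alkoxide 4 (not isolated)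
Conditions: MeLi (1.05 equiv), Et2O, −78 → 0 °C; n-BuLi (2.2 equiv), TMEDA, 0 °C → rt; CuBr·SMe2 (20 mol %), prenyl bromide (3 equiv), −78 °C → rt; H2O
Reagents that add atoms: methyllithium, [Li]C; prenyl bromide (1-bromo-3-methylbut-2-ene), CC(C)=CCBr
Why: 1,2-Addition of MeLi gives alkoxide 3, whose O–Li and the neighbouring methoxy group jointly direct ortho-lithiation (directed ortho-metalation) to the carbon between them while the OTIPS group shields the other two sites, and copper-catalysed SN2 allylation of aryllithium 4 installs the prenyl group; the carbinol centre is formed racemic and is removed in step 3.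

Step 3
Reactants: 5 1-[3-methoxy-2-(3-methylbut-2-en-1-yl)-5-(triisopropylsilyloxy)phenyl]ethan-1-ol
Product: 6 1-[3-methoxy-2-(3-methylbut-2-en-1-yl)-5-(triisopropylsilyloxy)phenyl]ethan-1-one
Conditions: Dess–Martin periodinane (1.3 equiv), CH2Cl2, 0 °C → rt
Reagents that add atoms: none
Why: Dess–Martin oxidation of the benzylic secondary alcohol to the methyl ketone under neutral conditions that should leave the trisubstituted alkene and the aryl silyl ether untouched.

Step 4
Reactants: 7 phloroglucinol (benzene-1,3,5-triol)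
Product: 8 3,5-bis(triisopropylsilyloxy)phenol
Conditions: TIPSCl (2.0 equiv), imidazole (4 equiv), DMF, 0 °C → rt; chromatography
Reagents that add atoms: triisopropylsilyl chloride, CC(C)[Si](Cl)(C(C)C)C(C)C
Why: Imidazole-mediated silylation; the triol is C3-symmetric, so the only issue is the degree of silylation, and two equivalents should give the bis-ether as the main component of a statistical mixture that is separated by chromatography (mono- and tris-ethers can be recycled).

Step 5
Reactants: 8 3,5-bis(triisopropylsilyloxy)phenol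
Product: 9 1-(3-methylbut-2-en-1-yloxy)-3,5-bis(triisopropylsilyloxy)benzene
Conditions: prenyl bromide (1.2 equiv), K2CO3 (1.5 equiv), acetone, 40 °C
Reagents that add atoms: prenyl bromide (1-bromo-3-methylbut-2-ene), CC(C)=CCBr
Why: Williamson ether synthesis: SN2 O-alkylation of the phenoxide at the primary allylic carbon; a weak base in acetone favours O- over C-alkylation and should leave the TIPS ethers intact.

Step 6
Reactants: 9 1-(3-methylbut-2-en-1-yloxy)-3,5-bis(triisopropylsilyloxy)benzene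
Product: 10 2-(2-methylbut-3-en-2-yl)-3,5-bis(triisopropylsilyloxy)phenol
Conditions: PhNEt2, 190 °C, sealed tube, Ar
Reagents that add atoms: none
Why: Aromatic Claisen rearrangement: a [3,3] shift through a chair transition state carries the prenyl group from oxygen to an ortho carbon with allylic inversion (hence the 1,1-dimethylallyl group), the two ortho carbons being equivalent by symmetry, and the amine solvent promotes tautomerisation of the dienone before Cope migration to the para carbon or acid-catalysed cyclisation can compete.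

Step 7
Reactants: 10 2-(2-methylbut-3-en-2-yl)-3,5-bis(triisopropylsilyloxy)phenol
Product: 12 O-[2-(2-methylbut-3-en-2-yl)-3,5-bis(triisopropylsilyloxy)phenyl]hydroxylamine, via sodium phenoxide 11 (not isolated)
Conditions: NaH (1.05 equiv), THF, 0 °C; MSH (1.2 equiv), CH2Cl2, 0 °C; crude product used at once
Reagents that add atoms: O-mesitylsulfonylhydroxylamine (MSH), Cc1cc(C)c(S(=O)(=O)ON)c(C)c1
Why: Electrophilic amination: the phenoxide oxygen attacks the nitrogen of MSH in an SN2 displacement of mesitylenesulfonate, the small NH2 electrophile being able to reach the oxygen next to the quaternary carbon, while the TIPS ethers resist attack by the phenoxide.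

Step 8
Reactants: 12 O-[2-(2-methylbut-3-en-2-yl)-3,5-bis(triisopropylsilyloxy)phenyl]hydroxylamine; 6 1-[3-methoxy-2-(3-methylbut-2-en-1-yl)-5-(triisopropylsilyloxy)phenyl]ethan-1-one
Product: 13 1-[3-methoxy-2-(3-methylbut-2-en-1-yl)-5-(triisopropylsilyloxy)phenyl]ethan-1-one O-[2-(2-methylbut-3-en-2-yl)-3,5-bis(triisopropylsilyloxy)phenyl]oxime (E drawn; an E/Z mixture is acceptable)
Conditions: PPTS (10 mol %), 4 Å MS, EtOH/THF, 50 °C
Reagents that add atoms: none
Why: Acid-catalysed condensation (oxime ether formation) of the α-effect nucleophile with the methyl ketone; the C=N geometry is irrelevant because it is lost on N-acylation in step 9.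

Step 9
Reactants: 13 O-aryl ketoxime ether
Product: 17 2-[3-methoxy-2-(3-methylbut-2-en-1-yl)-5-(triisopropylsilyloxy)phenyl]-7-(2-methylbut-3-en-2-yl)-4,6-bis(triisopropylsilyloxy)benzofuran, via N-trifluoroacetyl ene-hydroxylamine 14 (not isolated), via ortho-hydroxybenzyl N-acyl ketimine 15 (not isolated), via cyclic N-acyl aminal 16 (not isolated)
Conditions: TFAA (1.5 equiv), DMAP (3 equiv), CH2Cl2, 0 °C → rt
Reagents that add atoms: none
Why: TFAA acylates the oxime nitrogen and DMAP removes a methyl proton to give ene-hydroxylamine 14, whose weak N–O bond and O-aryl/N-vinyl 1,5-diene array should undergo a [3,3]-sigmatropic shift through a six-membered chair-like transition state at or below room temperature, forming C3–C3a as N–O breaks; rearomatisation gives ketimine 15. This is the acylation-accelerated variant of the oxa-Fischer conversion of O-aryl oxime ethers into benzofurans, a known entry to 2-arylbenzofurans. The furan ring then closes by 5-exo-trig addition of the O1 phenol to the N-acyl ketimine carbon (aminal 16), and loss of trifluoroacetamide through the 2-aryl-stabilised oxocarbenium ion aromatises the ring. No stereocentre survives: the aminal carbon of 16 is formed racemic and becomes sp2. The step needs ortho-regioselectivity and chemoselectivity: C3a is the only ortho carbon bearing hydrogen (C7 carries the quaternary 1,1-dimethylallyl group), the electron-rich trioxygenated ring accelerates the shift, and the DMAP-buffered aprotic medium should keep the acid-sensitive prenyl and 1,1-dimethylallyl alkenes and the TIPS ethers intact.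

Step 10
Reactants: 17 tris-TIPS-protected benzofuran
Product: 18 2-[5-hydroxy-3-methoxy-2-(3-methylbut-2-en-1-yl)phenyl]-7-(2-methylbut-3-en-2-yl)benzofuran-4,6-diol (CNP0169501.0)
Conditions: TBAF (3.5 equiv), AcOH (3.5 equiv), THF, 0 °C → rt, Ar
Reagents that add atoms: none
Why: Fluoride-mediated desilylation driven by Si–F bond formation; acetic acid buffers the phenoxides so that the electron-rich triphenol should not be oxidised and both C5 side chains remain untouched.

Compound list
1 | 3-hydroxy-5-methoxybenzaldehyde | O=Cc1cc(O)cc(OC)c1 | starting material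
2 | 3-methoxy-5-(triisopropylsilyloxy)benzaldehyde | O=Cc1cc(OC)cc(O[Si](C(C)C)(C(C)C)C(C)C)c1 | intermediate
3 | lithium 1-[3-methoxy-5-(triisopropylsilyloxy)phenyl]ethan-1-olate (racemic) | CC(O[Li])c1cc(OC)cc(O[Si](C(C)C)(C(C)C)C(C)C)c1 | intermediate (not isolated)
4 | lithium 1-[2-lithio-3-methoxy-5-(triisopropylsilyloxy)phenyl]ethan-1-olate (racemic) | CC(O[Li])c1cc(O[Si](C(C)C)(C(C)C)C(C)C)cc(OC)c1[Li] | intermediate (not isolated)
5 | 1-[3-methoxy-2-(3-methylbut-2-en-1-yl)-5-(triisopropylsilyloxy)phenyl]ethan-1-ol (racemic) | CC(O)c1cc(O[Si](C(C)C)(C(C)C)C(C)C)cc(OC)c1CC=C(C)C | intermediate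
6 | 1-[3-methoxy-2-(3-methylbut-2-en-1-yl)-5-(triisopropylsilyloxy)phenyl]ethan-1-one | CC(=O)c1cc(O[Si](C(C)C)(C(C)C)C(C)C)cc(OC)c1CC=C(C)C | intermediate
7 | phloroglucinol | Oc1cc(O)cc(O)c1 | starting material
8 | 3,5-bis(triisopropylsilyloxy)phenol | Oc1cc(O[Si](C(C)C)(C(C)C)C(C)C)cc(O[Si](C(C)C)(C(C)C)C(C)C)c1 | intermediate
9 | 1-(3-methylbut-2-en-1-yloxy)-3,5-bis(triisopropylsilyloxy)benzene | CC(C)=CCOc1cc(O[Si](C(C)C)(C(C)C)C(C)C)cc(O[Si](C(C)C)(C(C)C)C(C)C)c1 | intermediate
10 | 2-(2-methylbut-3-en-2-yl)-3,5-bis(triisopropylsilyloxy)phenol | C=CC(C)(C)c1c(O)cc(O[Si](C(C)C)(C(C)C)C(C)C)cc1O[Si](C(C)C)(C(C)C)C(C)C | intermediate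
11 | sodium 2-(2-methylbut-3-en-2-yl)-3,5-bis(triisopropylsilyloxy)phenolate | C=CC(C)(C)c1c([O-])cc(O[Si](C(C)C)(C(C)C)C(C)C)cc1O[Si](C(C)C)(C(C)C)C(C)C.[Na+] | intermediate (not isolated)
12 | O-[2-(2-methylbut-3-en-2-yl)-3,5-bis(triisopropylsilyloxy)phenyl]hydroxylamine | C=CC(C)(C)c1c(ON)cc(O[Si](C(C)C)(C(C)C)C(C)C)cc1O[Si](C(C)C)(C(C)C)C(C)C | intermediate
13 | (E)-1-[3-methoxy-2-(3-methylbut-2-en-1-yl)-5-(triisopropylsilyloxy)phenyl]ethan-1-one O-[2-(2-methylbut-3-en-2-yl)-3,5-bis(triisopropylsilyloxy)phenyl]oxime | C/C(=N\Oc1cc(O[Si](C(C)C)(C(C)C)C(C)C)cc(O[Si](C(C)C)(C(C)C)C(C)C)c1C(C)(C)C=C)c1cc(O[Si](C(C)C)(C(C)C)C(C)C)cc(OC)c1CC=C(C)C | intermediate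
14 | N-(aryloxy)-N-(1-arylvinyl)trifluoroacetamide (N-trifluoroacetyl ene-hydroxylamine of 13) | C=C(N(Oc1cc(O[Si](C(C)C)(C(C)C)C(C)C)cc(O[Si](C(C)C)(C(C)C)C(C)C)c1C(C)(C)C=C)C(=O)C(F)(F)F)c1cc(O[Si](C(C)C)(C(C)C)C(C)C)cc(OC)c1CC=C(C)C | intermediate (not isolated)
15 | N-{2-[2-hydroxy-3-(2-methylbut-3-en-2-yl)-4,6-bis(triisopropylsilyloxy)phenyl]-1-arylethylidene}trifluoroacetamide (aryl = 3-methoxy-2-prenyl-5-TIPSO-phenyl) | C=CC(C)(C)c1c(O)c(CC(=NC(=O)C(F)(F)F)c2cc(O[Si](C(C)C)(C(C)C)C(C)C)cc(OC)c2CC=C(C)C)c(O[Si](C(C)C)(C(C)C)C(C)C)cc1O[Si](C(C)C)(C(C)C)C(C)C | intermediate (not isolated)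
16 | 2-aryl-2-(trifluoroacetamido)-7-(2-methylbut-3-en-2-yl)-4,6-bis(triisopropylsilyloxy)-2,3-dihydrobenzofuran (racemic) | C=CC(C)(C)c1c(O[Si](C(C)C)(C(C)C)C(C)C)cc(O[Si](C(C)C)(C(C)C)C(C)C)c2c1OC(NC(=O)C(F)(F)F)(c1cc(O[Si](C(C)C)(C(C)C)C(C)C)cc(OC)c1CC=C(C)C)C2 | intermediate (not isolated)
17 | 2-[3-methoxy-2-(3-methylbut-2-en-1-yl)-5-(triisopropylsilyloxy)phenyl]-7-(2-methylbut-3-en-2-yl)-4,6-bis(triisopropylsilyloxy)benzofuran | C=CC(C)(C)c1c(O[Si](C(C)C)(C(C)C)C(C)C)cc(O[Si](C(C)C)(C(C)C)C(C)C)c2cc(-c3cc(O[Si](C(C)C)(C(C)C)C(C)C)cc(OC)c3CC=C(C)C)oc12 | intermediate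
18 | 2-[5-hydroxy-3-methoxy-2-(3-methylbut-2-en-1-yl)phenyl]-7-(2-methylbut-3-en-2-yl)benzofuran-4,6-diol | C=CC(C)(C)c1c(O)cc(O)c2cc(-c3cc(O)cc(OC)c3CC=C(C)C)oc12 | target

Total step count: 10. Longest linear sequence: 7 steps (steps 4–10, from phloroglucinol 7); the ketone branch (steps 1–3) joins at step 8.

Steps most likely to fail

Step 9 (key step). The risks are Friedel–Crafts trifluoroacetylation of the electron-rich ring or of benzofuran C3 competing with N-acylation, N–O cleavage without C–C bond formation, and stalling at the aminal stage. The fallback sets out from phenol 10 and ketone 6 and returns at 17 by the conventional alkyne annulation. Phenol 10 would be iodinated at its only free ortho carbon (NIS, CH2Cl2, −40 °C) to give 2-iodo-6-(2-methylbut-3-en-2-yl)-3,5-bis(triisopropylsilyloxy)phenol F1. The para carbon is shielded by two OTIPS groups, and ring iodination of the trioxygenated arene should outrun iodoetherification of the vinyl group. Ketone 6 would be converted (LDA, ClP(O)(OEt)2, THF, −78 °C) into diethyl 1-[3-methoxy-2-(3-methylbut-2-en-1-yl)-5-(triisopropylsilyloxy)phenyl]vinyl phosphate F2. Elimination with LDA (−78 °C → rt) would give 1-ethynyl-3-methoxy-2-(3-methylbut-2-en-1-yl)-5-(triisopropylsilyloxy)benzene F3. Sonogashira coupling of F1 with F3 (PdCl2(PPh3)2, CuI, Et3N, DMF, 60 °C) should give 2-(arylethynyl)-6-(2-methylbut-3-en-2-yl)-3,5-bis(triisopropylsilyloxy)phenol F4. Its 5-endo-dig cyclisation (CuI, Et3N, 80 °C) leads back to 17.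

Step 7. The risks are C-amination of the ambident electron-rich phenoxide, slow N–O bond formation at the hindered oxygen, and decomposition of the electron-rich O-arylhydroxylamine before it is condensed. The fallback sets out from phenol 10 and ketone 6 and returns at 17 without an N–O tether. Phenol 10 would be brominated at the free ortho carbon (NBS, CH2Cl2, −78 °C) to give 2-bromo-6-(2-methylbut-3-en-2-yl)-3,5-bis(triisopropylsilyloxy)phenol F5. Palladium-catalysed enolate α-arylation of ketone 6 with F5 (Pd2(dba)3, 1,2-bis(di-tert-butylphosphinomethyl)benzene, NaOt-Bu, toluene, 80 °C) should give 2-[2-hydroxy-3-(2-methylbut-3-en-2-yl)-4,6-bis(triisopropylsilyloxy)phenyl]-1-[3-methoxy-2-(3-methylbut-2-en-1-yl)-5-(triisopropylsilyloxy)phenyl]ethan-1-one F6. Cyclodehydration of F6 (PPTS, toluene, 80 °C) leads back to 17.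

Step 2. The risks are incomplete or misdirected lithiation (at a carbon flanking OTIPS), SN2′ allylation that would deliver the branched C5 isomer, and silyl loss or migration under the strongly basic conditions. The fallback sets out from aldehyde 1 and returns at alcohol 5, replacing directed metalation by electrophilic substitution and cross-coupling. Bromination of 1 para to the free hydroxyl group (NBS, MeCN, 0 °C; regioisomers, if formed, removed by chromatography) would give 2-bromo-5-hydroxy-3-methoxybenzaldehyde F7. Silylation (TIPSCl, imidazole, DMF) would give 2-bromo-3-methoxy-5-(triisopropylsilyloxy)benzaldehyde F8. Stille coupling with tributyl(3-methylbut-2-en-1-yl)stannane (Pd(PPh3)4, DMF, 90 °C) should give 3-methoxy-2-(3-methylbut-2-en-1-yl)-5-(triisopropylsilyloxy)benzaldehyde F9. Addition of MeMgBr (THF, −78 °C) leads back to 5.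

Further compounds
F1 | step 9 | 2-iodo-6-(2-methylbut-3-en-2-yl)-3,5-bis(triisopropylsilyloxy)phenol | C=CC(C)(C)c1c(O)c(I)c(O[Si](C(C)C)(C(C)C)C(C)C)cc1O[Si](C(C)C)(C(C)C)C(C)C
F2 | step 9 | diethyl 1-[3-methoxy-2-(3-methylbut-2-en-1-yl)-5-(triisopropylsilyloxy)phenyl]vinyl phosphate | C=C(OP(=O)(OCC)OCC)c1cc(O[Si](C(C)C)(C(C)C)C(C)C)cc(OC)c1CC=C(C)C
F3 | step 9 | 1-ethynyl-3-methoxy-2-(3-methylbut-2-en-1-yl)-5-(triisopropylsilyloxy)benzene | C#Cc1cc(O[Si](C(C)C)(C(C)C)C(C)C)cc(OC)c1CC=C(C)C
F4 | step 9 | 2-{[3-methoxy-2-(3-methylbut-2-en-1-yl)-5-(triisopropylsilyloxy)phenyl]ethynyl}-6-(2-methylbut-3-en-2-yl)-3,5-bis(triisopropylsilyloxy)phenol | C=CC(C)(C)c1c(O)c(C#Cc2cc(O[Si](C(C)C)(C(C)C)C(C)C)cc(OC)c2CC=C(C)C)c(O[Si](C(C)C)(C(C)C)C(C)C)cc1O[Si](C(C)C)(C(C)C)C(C)C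
F5 | step 7 | 2-bromo-6-(2-methylbut-3-en-2-yl)-3,5-bis(triisopropylsilyloxy)phenol | C=CC(C)(C)c1c(O)c(Br)c(O[Si](C(C)C)(C(C)C)C(C)C)cc1O[Si](C(C)C)(C(C)C)C(C)C
F6 | step 7 | 2-[2-hydroxy-3-(2-methylbut-3-en-2-yl)-4,6-bis(triisopropylsilyloxy)phenyl]-1-[3-methoxy-2-(3-methylbut-2-en-1-yl)-5-(triisopropylsilyloxy)phenyl]ethan-1-one | C=CC(C)(C)c1c(O)c(CC(=O)c2cc(O[Si](C(C)C)(C(C)C)C(C)C)cc(OC)c2CC=C(C)C)c(O[Si](C(C)C)(C(C)C)C(C)C)cc1O[Si](C(C)C)(C(C)C)C(C)C
F7 | step 2 | 2-bromo-5-hydroxy-3-methoxybenzaldehyde | O=Cc1cc(O)cc(OC)c1Br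
F8 | step 2 | 2-bromo-3-methoxy-5-(triisopropylsilyloxy)benzaldehyde | O=Cc1cc(O[Si](C(C)C)(C(C)C)C(C)C)cc(OC)c1Br
F9 | step 2 | 3-methoxy-2-(3-methylbut-2-en-1-yl)-5-(triisopropylsilyloxy)benzaldehyde | O=Cc1cc(O[Si](C(C)C)(C(C)C)C(C)C)cc(OC)c1CC=C(C)C
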